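## Structural features

The target is a (3R)-isoflavan, numbered in the usual way: ring C is the pyran O1–C2–C3–C4, ring A is the fused benzene C4a–C8a, and ring B (C1'–C6') hangs from C3. Ring A is a fully differentiated phloroglucinol: O1 is the ring ether, O5 is methylated, O7 is a free phenol hydrogen-bonded to a formyl group on C8, and C6 is the only aromatic CH. Ring B is a resorcinol in which O2' is tied to C3' through a 2,2-dimethyl-2H-pyran (a chromene), while O4' is a free phenol. C3 is the only stereocentre; it is benzylic to ring B, sits between two methylene groups with no neighbouring centre to relay from, and is configurationally safe only while no carbonyl group is attached to it. The fragile parts are the chromene alkene (acid, hydrogenation), the aldehyde and the two electron-rich rings. The difficulty is threefold: setting an isolated benzylic centre catalytically, telling O1, O5 and O7 and the positions C6 and C8 apart on ring A, and telling O2' from O4' on ring B. The key step uses the fact that C3 and C4 are adjacent carbons, each benzylic to a different ring, and that O2' is ortho to C1'. A benzyl ether from O2' to C4 therefore places a C4–H bond five atoms from a carbene at C3, and the five-membered ether so formed can later be cut at C4–O2' to return the phenol on which the pyran is built.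

## Logic of the disconnections

**20 from 19.** The two O–CH2OMe acetal bonds on O7 and O4' are the last to be cut. Both phenols must stay masked to the end: O4' so that only O2' is propargylated, O7 so that ring A shows a single free phenol when C8 is formylated. The skeleton is unchanged, but the oxygens stay differentiated. The forward step needs an acid mild enough for the chromene and the aldehyde. A methyl ether on O7 could not be told from the O5 methyl ether at this point, which is why O7 is carried as a methoxymethyl ether from the first step.

**19 from 18.** O1–C2 is cut. C2 is a primary carbinol carbon, so an intramolecular phenol alkylation closes ring C without touching C3. This opens ring C and exposes O1–H. The forward step needs an acidic phenol and a single free phenol in 18.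

**18 from 17.** The C8–CHO bond is cut. With O1–H free, C8 is its only open ortho position and C6 is para to it, so an ortho-specific phenoxide-directed formylation answers the C6/C8 question. For this reason ring C is closed after the formylation and not before. The demand is that O7 and O4' carry no free hydroxyl.

**17 from 16.** The O1–Si bond is restored. O1 must be masked while O2' is alkylated and is freed only when C4 is a plain methylene, so desilylation cannot trigger quinone methide chemistry.

**16 from 14 and 13.** The pyran is removed by cutting C3'–C(vinyl) and then O2'–CMe2. This strips ring B back to a phenol. The forward steps need O2' to be the only free phenol in 13; C1' is substituted, so the sigmatropic shift can only end at C3'.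

**13 from 12.** The C4–O2' bond is reconnected. This turns an open 2,3-diarylpropanol into a dihydrobenzofuran whose ring can be made by C–H insertion; the C4 centre of 12 is sacrificed in the forward direction. Hydrogenolysis must come before any alkene exists and must spare the silyl and acetal groups.

**12 from 11.** C2 is returned to the ester level. The ester is what makes the carbene at C3 a stabilised donor–acceptor carbene. The reduction must be non-basic and cold, because C3 of 11 is alpha to the ester and cis to a large aryl group.

**11 from 10.** The C3–C4 bond is cut (key step). One ring, one skeletal bond and both stereocentres go in a single catalytic operation, and 10 is an achiral, flexible ether. The demand is enantioface selection at the carbene and insertion into the one reachable C–H.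

**10 from 9.** The C=N2 group is removed; 9 is a plain arylacetate open to base-mediated diazo transfer.

**9 from 8 and 4.** The O2'–C4 ether bond is cut, which splits the molecule into its ring B and ring A halves. The ester is already at the right oxidation level in 8: a one-carbon homologation after the union would meet an acid-labile trioxygenated benzyl ether and a base-labile aryl silyl ether. The forward etherification must run near neutrality because 4 ionises easily.

**8 from 6 and 5.** The O4'–CH2OMe bond and the ester C–OMe bond are cut, and the ester is folded back onto O2' as a lactone. The lactone of 6 hides O2' and the carboxyl together, so O4' is the only phenol to protect; methanolysis then releases O2'–H alone.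

**4 from 3, 2 and 1.** The benzylic C–H (from the aldehyde), O1–Si and O7–CH2OMe bonds are cut in turn. In 1 the O5 methyl ether is already present, and the hydroxyl next to the aldehyde is chelated, so the other one is protected first.

## Other disconnections considered

**Alternative 1:** The cut is O1–C8a. In the forward sense the primary alkoxide of A2, whose ring A carries fluorine on both carbons flanking a formyl group, would displace the fluoride on C8a through a Meisenheimer adduct stabilised by the ortho aldehyde, closing ring C as A1.
- In its favour: the formyl carbon is in place from the start, the tether reaches only C8a, no protecting group is needed on O1 or O7, and the chromene is indifferent to base.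
- Against it here: the substitution creates no stereocentre, so C3 of A2 must come from a separate asymmetric operation that this plan leaves open. The fluorine on C7 of A1 must then be exchanged for hydroxyl by a second substitution next to an aldehyde that is itself open to attack. The chromene must also be carried through the whole assembly of A2.
- Comparison: on the C6/C8 question the two plans are equal, since both fix C8 without ambiguity. On protecting groups, and in having neither a sacrificial stereocentre nor a hydrogenolysis, Alternative 1 is the better. On stereocontrol the chosen plan is stronger, because it sets C3 in the same catalytic step that joins C3 to C4. Step counts would be close once a source of chiral A2 is included.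

**Alternative 2:** The cuts are C3–C4 and O1–C2. Base would release an ortho-quinone methide from sulfone A4 by loss of sulfinate. The enamine formed from arylacetaldehyde A5 and a chiral secondary amine would add to its methylene carbon (C4), and the phenoxide would close on the aldehyde carbon (C2) to give lactol A3.
- In its favour: two bonds, ring C and the C3 centre arise in one metal-free catalytic step from two fragments of similar size. One reductive removal of the anomeric hydroxyl would then give the isoflavan. This is fewer operations than the reduction, hydrogenolysis and recyclisation of the chosen plan, and here Alternative 2 is the better.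
- Against it here: A5 is prone to self-condensation and its enamine is conjugated with ring B, so reactivity and facial control are less secure than with alkyl aldehydes. In A3, C3 stays alpha to a masked aldehyde that can reopen while the amine is present, so the centre can erode until C2 is reduced. The deoxygenation needs a Lewis acid and a silane beside an acetal protecting group. Ring A of A3 has two methyl ethers, so O7 would need the same redesign as in the chosen plan.
- Comparison: the benzyl ether on O2' must be hydrogenolysed before the chromene is made, and the pyran and the C8 formyl group remain to be installed, so the late tasks are equal. Both plans set C3 by face selection at a trigonal carbon (enamine or carbene). The carbene route makes that centre configurationally stable after one reduction, whereas the enamine route keeps it labile for longer.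

**Alternative 3:** The cut is made in cyclobutanone A7, between the carbonyl carbon and one of its two enantiotopic methylene groups. Hydrogen peroxide would add to the ketone activated by a chiral phosphoric acid, and in the Criegee-type adduct one methylene would migrate to oxygen, giving lactone A6 with the C2–O bond and the C3 centre.
- In its favour: it is a metal-free desymmetrisation of a prochiral ketone. The new centre is beta to the carbonyl and cannot epimerise by enolisation, which is better than ester 11 of the chosen plan and equal to it after step 9.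
- Against it here: A6 contains ring B only, and its four carbons do not map onto ring C, which has three carbons between O1 and C4a. The lactone carbonyl carbon has no counterpart. It would have to be excised after ring A had been attached at the alpha-methylene (an enolate arylation with a hindered trioxygenated aryl halide), or ring A would have to be built around it. The O–C2 bond made in the key step survives only if ring C is closed by an aryl C–O coupling at C8a and not by displacement at C2. A7 must itself be made by a cycloaddition–dehalogenation sequence.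
- Comparison: both plans rest enantiocontrol on a chiral catalyst acting on a prochiral unit, and neither is clearly superior there. In bond economy the chosen plan is stronger, because its key step joins the two aromatic halves while creating C3. The step count of Alternative 3 would in all likelihood be higher.

Key step: step 8

Assumption: 1 and 5 are taken as purchasable.

Assumption: Rh2(S-PTTL)4 is taken to deliver the (2R,3S) cis isomer 11, by analogy with closely related closures; if the substrate responded in the opposite sense, the mirror-image catalyst Rh2(R-PTTL)4 would be used with nothing else changed.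

Abbreviations in the steps: MOM = methoxymethyl, TBS = tert-butyldimethylsilyl, MOMO and TBSO the corresponding ether groups.

## Route

Step 1
Reactants: 1 2,4-dihydroxy-6-methoxybenzaldehyde
Product: 2 2-hydroxy-6-methoxy-4-(MOMO)benzaldehyde
Conditions: MOMCl (1.05 equiv), i-Pr2NEt, CH2Cl2, 0 °C
Reagents that add atoms: chloromethyl methyl ether COCCl
Why: The hydroxyl next to the aldehyde is held in a hydrogen bond and is the poorer nucleophile, so one equivalent of MOMCl should alkylate only the para hydroxyl (chelation-controlled Williamson-type O-alkylation). This puts the removable group on the future O7, while the future O5 already carries its methyl group.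

Step 2
Reactants: 2 2-hydroxy-6-methoxy-4-(MOMO)benzaldehyde
Product: 3 2-(TBSO)-6-methoxy-4-(MOMO)benzaldehyde
Conditions: TBSCl, imidazole, DMF, rt
Reagents that add atoms: tert-butyldimethylsilyl chloride CC(C)(C)[Si](C)(C)Cl
Why: Silyl ether formation on the remaining phenol masks the future O1 with a group that fluoride removes without touching MOM ethers.

Step 3
Reactants: 3 2-(TBSO)-6-methoxy-4-(MOMO)benzaldehyde
Product: 4 [2-(TBSO)-6-methoxy-4-(MOMO)phenyl]methanol
Conditions: NaBH4, THF–EtOH, 0 °C
Reagents that add atoms: none
Why: Borohydride reduction of an aryl aldehyde; low temperature and a buffered quench should keep the benzylic alkoxide from drawing the silyl group across from the neighbouring oxygen.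

Step 4
Reactants: 5 2-(2,4-dihydroxyphenyl)acetic acid
Product: 6 6-hydroxy-1-benzofuran-2(3H)-one
Conditions: TsOH·H2O (cat.), toluene, reflux, Dean–Stark
Reagents that add atoms: none
Why: Acid-catalysed lactonisation of a 2-hydroxyphenylacetic acid with azeotropic removal of water ties O2' and the carboxyl group into one ring and leaves O4' as the only free phenol.

Step 5
Reactants: 6 6-hydroxy-1-benzofuran-2(3H)-one
Product: 8 methyl 2-[2-hydroxy-4-(MOMO)phenyl]acetate, via 6-(MOMO)-1-benzofuran-2(3H)-one 7 (not isolated)
Conditions: MOMCl, i-Pr2NEt, CH2Cl2, 0 °C; then MeOH, K2CO3 (cat.), 0 °C to rt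
Reagents that add atoms: chloromethyl methyl ether COCCl; methanol CO
Why: O-alkylation of the single free phenol is followed by base-catalysed methanolysis of the aryl lactone (transesterification of an activated phenyl ester), which releases O2'–H and the methyl ester in one flask. Methanol destroys excess MOMCl before the new phenoxide appears.

Step 6
Reactants: 8 methyl 2-[2-hydroxy-4-(MOMO)phenyl]acetate; 4 [2-(TBSO)-6-methoxy-4-(MOMO)phenyl]methanol
Product: 9 methyl 2-[2-{[2-(TBSO)-6-methoxy-4-(MOMO)phenyl]methoxy}-4-(MOMO)phenyl]acetate
Conditions: PPh3, DIAD, THF, 0 °C to rt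
Reagents that add atoms: none
Why: Mitsunobu etherification of a phenol with a primary benzylic alcohol forms the O2'–C4 bond near neutrality, which the acid-labile trioxygenated benzyl system and the aryl silyl ether should tolerate. Slow addition of DIAD limits ionisation of the activated alcohol.

Step 7
Reactants: 9 methyl 2-[2-{[2-(TBSO)-6-methoxy-4-(MOMO)phenyl]methoxy}-4-(MOMO)phenyl]acetate
Product: 10 methyl 2-diazo-2-[2-{[2-(TBSO)-6-methoxy-4-(MOMO)phenyl]methoxy}-4-(MOMO)phenyl]acetate
Conditions: p-ABSA, DBU, MeCN, 0 °C to rt
Reagents that add atoms: 4-acetamidobenzenesulfonyl azide CC(=O)Nc1ccc(cc1)S(=O)(=O)N=[N+]=[N-]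
Why: Regitz diazo transfer to an arylacetate: the DBU enolate attacks the sulfonyl azide and the sulfonamide leaves. Dry conditions and low temperature protect the aryl silyl ether.

Step 8
Reactants: 10 methyl 2-diazo-2-[2-{[2-(TBSO)-6-methoxy-4-(MOMO)phenyl]methoxy}-4-(MOMO)phenyl]acetate
Product: 11 methyl (2R,3S)-2-[2-(TBSO)-6-methoxy-4-(MOMO)phenyl]-6-(MOMO)-2,3-dihydro-1-benzofuran-3-carboxylate
Conditions: Rh2(S-PTTL)4 (dirhodium tetrakis[N-phthaloyl-(S)-tert-leucinate], 1 mol%), toluene, −60 °C
Reagents that add atoms: none
Why: The dirhodium carboxylate takes up the diazo carbon, N2 leaves, and an electrophilic donor–acceptor rhodium carbene is formed at C3. The carbene carbon inserts into a C4–H bond of the O2' benzyl ether through a concerted, asynchronous three-centre transition state with hydride-shift character. The closest known reaction type is the dirhodium-carboxylate-catalysed enantioselective intramolecular C–H insertion of aryldiazoacetates into benzylic ether C–H bonds, which gives cis-2-aryl-2,3-dihydrobenzofuran-3-carboxylates. The ring closes as a five-membered ether by formal 1,5-insertion (C3, C1', C2', O2', C4). C3 is fixed by the chiral phthalimido-carboxylate ligands, which leave one face of the carbene open. C4 follows from the transition-state geometry, which places the ring A aryl group and the ester cis under kinetic control. The step needs insertion to win over carbene dimerisation, ylide formation and arene addition: the C4–H bond is the only one within reach and is activated both by the ether oxygen and by the electron-rich ring A, both ortho positions of ring A are substituted, and the other oxygens are too remote for small-ring ylides. Because C4 is erased later, only the sense at C3 has to be right, and the (2R,3S) isomer maps onto (3R) in the target.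

Step 9
Reactants: 11 methyl (2R,3S)-2-[2-(TBSO)-6-methoxy-4-(MOMO)phenyl]-6-(MOMO)-2,3-dihydro-1-benzofuran-3-carboxylate
Product: 12 [(2R,3R)-2-[2-(TBSO)-6-methoxy-4-(MOMO)phenyl]-6-(MOMO)-2,3-dihydro-1-benzofuran-3-yl]methanol
Conditions: i-Bu2AlH, CH2Cl2, −78 °C
Reagents that add atoms: none
Why: Hydride reduction of the ester to the primary alcohol in a cold, non-basic medium removes the only acidifying group next to C3 before the cis ester can epimerise. The change of descriptor at C3 is a priority effect only.

Step 10
Reactants: 12 [(2R,3R)-2-[2-(TBSO)-6-methoxy-4-(MOMO)phenyl]-6-(MOMO)-2,3-dihydro-1-benzofuran-3-yl]methanol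
Product: 13 2-[(2R)-1-[2-(TBSO)-6-methoxy-4-(MOMO)phenyl]-3-hydroxypropan-2-yl]-5-(MOMO)phenol
Conditions: H2 (1 atm), Pd/C, EtOAc, rt
Reagents that add atoms: none
Why: Catalytic hydrogenolysis of a benzyl aryl ether: the C4–O2' bond is benzylic to the electron-rich ring A and should cleave on palladium, turning C4 into a methylene and freeing O2'–H. C3 carries no benzylic oxygen and is untouched, no alkene is present yet, and silyl and MOM ethers are inert in a neutral ester solvent.

Step 11
Reactants: 13 2-[(2R)-1-[2-(TBSO)-6-methoxy-4-(MOMO)phenyl]-3-hydroxypropan-2-yl]-5-(MOMO)phenol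
Product: 14 (2R)-3-[2-(TBSO)-6-methoxy-4-(MOMO)phenyl]-2-{4-(MOMO)-2-[(2-methylbut-3-yn-2-yl)oxy]phenyl}propan-1-ol
Conditions: 3-chloro-3-methylbut-1-yne, DBU, CuCl2 (cat.), MeCN, 0 °C
Reagents that add atoms: 3-chloro-3-methylbut-1-yne CC(C)(Cl)C#C
Why: Copper-catalysed O-propargylation of a phenol with a tertiary propargylic chloride (through a copper acetylide-derived electrophile) tolerates ortho-substituted phenols. Only O2'–H is acidic enough to react under DBU, so the primary alcohol is left alone.

Step 12
Reactants: 14 (2R)-3-[2-(TBSO)-6-methoxy-4-(MOMO)phenyl]-2-{4-(MOMO)-2-[(2-methylbut-3-yn-2-yl)oxy]phenyl}propan-1-ol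
Product: 16 (2R)-3-[2-(TBSO)-6-methoxy-4-(MOMO)phenyl]-2-[5-(MOMO)-2,2-dimethyl-2H-chromen-8-yl]propan-1-ol, via ortho-allenylphenol 15 (not isolated)
Conditions: o-xylene, 140 °C
Reagents that add atoms: none
Why: Aryl propargyl ether Claisen rearrangement: the [3,3]-shift ends at C3', the only free ortho carbon, and enolisation gives 15. A 1,5-hydrogen shift and an oxa-6π electrocyclisation then close the 2,2-dimethyl-2H-pyran with O2' as ring oxygen.

Step 13
Reactants: 16 (2R)-3-[2-(TBSO)-6-methoxy-4-(MOMO)phenyl]-2-[5-(MOMO)-2,2-dimethyl-2H-chromen-8-yl]propan-1-ol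
Product: 17 2-{(2R)-3-hydroxy-2-[5-(MOMO)-2,2-dimethyl-2H-chromen-8-yl]propyl}-3-methoxy-5-(MOMO)phenol
Conditions: Bu4NF, THF, 0 °C
Reagents that add atoms: none
Why: Fluoride cleavage of the aryl silyl ether frees O1–H. C4 is now a methylene without a leaving group, so the phenoxide cannot expel anything to form a quinone methide.

Step 14
Reactants: 17 2-{(2R)-3-hydroxy-2-[5-(MOMO)-2,2-dimethyl-2H-chromen-8-yl]propyl}-3-methoxy-5-(MOMO)phenol
Product: 18 2-hydroxy-3-{(2R)-3-hydroxy-2-[5-(MOMO)-2,2-dimethyl-2H-chromen-8-yl]propyl}-4-methoxy-6-(MOMO)benzaldehyde
Conditions: MgCl2, Et3N, (CH2O)n, THF, reflux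
Reagents that add atoms: paraformaldehyde (formaldehyde unit) C=O
Why: Magnesium-mediated ortho-formylation of a phenol (Casnati–Skattebøl type): formaldehyde is delivered inside the magnesium phenoxide chelate only ortho to O1, and C8 is the one open ortho position while C6 is para. A second formaldehyde unit accepts the hydride from the intermediate benzylic alkoxide.

Step 15
Reactants: 18 2-hydroxy-3-{(2R)-3-hydroxy-2-[5-(MOMO)-2,2-dimethyl-2H-chromen-8-yl]propyl}-4-methoxy-6-(MOMO)benzaldehyde
Product: 19 (3R)-5-methoxy-7-(MOMO)-3-[5-(MOMO)-2,2-dimethyl-2H-chromen-8-yl]-3,4-dihydro-2H-chromene-8-carbaldehyde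
Conditions: PPh3, DIAD, THF, 0 °C to rt
Reagents that add atoms: none
Why: Intramolecular Mitsunobu etherification (6-exo-tet) of the acidic salicylaldehyde-type phenol onto the primary carbinol closes ring C. Displacement occurs at C2, so C3 is not involved.

Step 16
Reactants: 19 (3R)-5-methoxy-7-(MOMO)-3-[5-(MOMO)-2,2-dimethyl-2H-chromen-8-yl]-3,4-dihydro-2H-chromene-8-carbaldehyde
Product: 20 (3R)-7-hydroxy-3-(5-hydroxy-2,2-dimethyl-2H-chromen-8-yl)-5-methoxy-3,4-dihydro-2H-chromene-8-carbaldehyde
Conditions: HCl (2 M aq), MeOH–THF, 40 °C
Reagents that add atoms: none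
Why: Acid-catalysed acetal exchange removes both MOM ethers; the one on O7 is assisted by the ortho formyl group. Dilute acid at moderate temperature is expected to leave the chromene alkene and the ring C ether intact.

## Compound list

1 | 2,4-dihydroxy-6-methoxybenzaldehyde | COc1cc(O)cc(O)c1C=O | starting material
2 | 2-hydroxy-6-methoxy-4-(methoxymethoxy)benzaldehyde | COCOc1cc(O)c(C=O)c(OC)c1 | intermediate
3 | 2-[(tert-butyldimethylsilyl)oxy]-6-methoxy-4-(methoxymethoxy)benzaldehyde | COCOc1cc(OC)c(C=O)c(O[Si](C)(C)C(C)(C)C)c1 | intermediate
4 | {2-[(tert-butyldimethylsilyl)oxy]-6-methoxy-4-(methoxymethoxy)phenyl}methanol | COCOc1cc(OC)c(CO)c(O[Si](C)(C)C(C)(C)C)c1 | intermediate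
5 | 2-(2,4-dihydroxyphenyl)acetic acid | OC(=O)Cc1ccc(O)cc1O | starting material
6 | 6-hydroxy-1-benzofuran-2(3H)-one | O=C1Cc2ccc(O)cc2O1 | intermediate
7 | 6-(methoxymethoxy)-1-benzofuran-2(3H)-one | O=C1Cc2ccc(OCOC)cc2O1 | intermediate
8 | methyl 2-[2-hydroxy-4-(methoxymethoxy)phenyl]acetate | COC(=O)Cc1ccc(OCOC)cc1O | intermediate
9 | methyl 2-[2-({2-[(tert-butyldimethylsilyl)oxy]-6-methoxy-4-(methoxymethoxy)phenyl}methoxy)-4-(methoxymethoxy)phenyl]acetate | COC(=O)Cc1ccc(OCOC)cc1OCc1c(OC)cc(OCOC)cc1O[Si](C)(C)C(C)(C)C | intermediate
10 | methyl 2-diazo-2-[2-({2-[(tert-butyldimethylsilyl)oxy]-6-methoxy-4-(methoxymethoxy)phenyl}methoxy)-4-(methoxymethoxy)phenyl]acetate | COC(=O)C(=[N+]=[N-])c1ccc(OCOC)cc1OCc1c(OC)cc(OCOC)cc1O[Si](C)(C)C(C)(C)C | intermediate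
11 | methyl (2R,3S)-2-{2-[(tert-butyldimethylsilyl)oxy]-6-methoxy-4-(methoxymethoxy)phenyl}-6-(methoxymethoxy)-2,3-dihydro-1-benzofuran-3-carboxylate | O1[C@@H](c2c(OC)cc(OCOC)cc2O[Si](C)(C)C(C)(C)C)[C@H](c2ccc(OCOC)cc21)C(=O)OC | intermediate
12 | [(2R,3R)-2-{2-[(tert-butyldimethylsilyl)oxy]-6-methoxy-4-(methoxymethoxy)phenyl}-6-(methoxymethoxy)-2,3-dihydro-1-benzofuran-3-yl]methanol | O1[C@@H](c2c(OC)cc(OCOC)cc2O[Si](C)(C)C(C)(C)C)[C@H](c2ccc(OCOC)cc21)CO | intermediate
13 | 2-[(2R)-1-{2-[(tert-butyldimethylsilyl)oxy]-6-methoxy-4-(methoxymethoxy)phenyl}-3-hydroxypropan-2-yl]-5-(methoxymethoxy)phenol | OC[C@H](Cc1c(OC)cc(OCOC)cc1O[Si](C)(C)C(C)(C)C)c1ccc(OCOC)cc1O | intermediate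
14 | (2R)-3-{2-[(tert-butyldimethylsilyl)oxy]-6-methoxy-4-(methoxymethoxy)phenyl}-2-{4-(methoxymethoxy)-2-[(2-methylbut-3-yn-2-yl)oxy]phenyl}propan-1-ol | OC[C@H](Cc1c(OC)cc(OCOC)cc1O[Si](C)(C)C(C)(C)C)c1ccc(OCOC)cc1OC(C)(C)C#C | intermediate
15 | 6-[(2R)-1-{2-[(tert-butyldimethylsilyl)oxy]-6-methoxy-4-(methoxymethoxy)phenyl}-3-hydroxypropan-2-yl]-3-(methoxymethoxy)-2-(3-methylbuta-1,2-dien-1-yl)phenol | OC[C@H](Cc1c(OC)cc(OCOC)cc1O[Si](C)(C)C(C)(C)C)c1ccc(OCOC)c(C=C=C(C)C)c1O | intermediate
16 | (2R)-3-{2-[(tert-butyldimethylsilyl)oxy]-6-methoxy-4-(methoxymethoxy)phenyl}-2-[5-(methoxymethoxy)-2,2-dimethyl-2H-chromen-8-yl]propan-1-ol | OC[C@H](Cc1c(OC)cc(OCOC)cc1O[Si](C)(C)C(C)(C)C)c1ccc(OCOC)c2c1OC(C)(C)C=C2 | intermediate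
17 | 2-{(2R)-3-hydroxy-2-[5-(methoxymethoxy)-2,2-dimethyl-2H-chromen-8-yl]propyl}-3-methoxy-5-(methoxymethoxy)phenol | OC[C@H](Cc1c(OC)cc(OCOC)cc1O)c1ccc(OCOC)c2c1OC(C)(C)C=C2 | intermediate
18 | 2-hydroxy-3-{(2R)-3-hydroxy-2-[5-(methoxymethoxy)-2,2-dimethyl-2H-chromen-8-yl]propyl}-4-methoxy-6-(methoxymethoxy)benzaldehyde | OC[C@H](Cc1c(OC)cc(OCOC)c(C=O)c1O)c1ccc(OCOC)c2c1OC(C)(C)C=C2 | intermediate
19 | (3R)-5-methoxy-7-(methoxymethoxy)-3-[5-(methoxymethoxy)-2,2-dimethyl-2H-chromen-8-yl]-3,4-dihydro-2H-chromene-8-carbaldehyde | COc1cc(OCOC)c(C=O)c2c1C[C@H](c1ccc(OCOC)c3c1OC(C)(C)C=C3)CO2 | intermediate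
20 | (3R)-7-hydroxy-3-(5-hydroxy-2,2-dimethyl-2H-chromen-8-yl)-5-methoxy-3,4-dihydro-2H-chromene-8-carbaldehyde | COc1cc(O)c(C=O)c2c1C[C@H](c1ccc(O)c3c1OC(C)(C)C=C3)CO2 | target

## Step count and least certain steps

Total number of steps: 16. Longest linear sequence: 14 (steps 1–3, then 6–16).

**Step 8 (key step).** The most likely failure is loss of enantioface control or a slow insertion, because the ring A aryl group on C4 is flanked by two ortho substituents; carbene dimerisation would then gain ground. The fallback replaces carbene insertion by an auxiliary-controlled aldol addition. It sets out from 8 (and uses 3) and returns at 13.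
- 8 would be benzylated on O2' (BnBr, K2CO3, DMF) to methyl 2-[2-(benzyloxy)-4-(methoxymethoxy)phenyl]acetate F1.
- F1 would be saponified (LiOH, THF–H2O) to 2-[2-(benzyloxy)-4-(methoxymethoxy)phenyl]acetic acid F2.
- F2 would be joined through its mixed pivalic anhydride to lithiated (S)-4-benzyl-1,3-oxazolidin-2-one, giving (4S)-4-benzyl-3-{2-[2-(benzyloxy)-4-(methoxymethoxy)phenyl]acetyl}-1,3-oxazolidin-2-one F3.
- Enolisation with Bu2BOTf and i-Pr2NEt and addition to 3 should give the Evans syn-aldol product (4S)-4-benzyl-3-[(2S,3S)-2-[2-(benzyloxy)-4-(methoxymethoxy)phenyl]-3-{2-[(tert-butyldimethylsilyl)oxy]-6-methoxy-4-(methoxymethoxy)phenyl}-3-hydroxypropanoyl]-1,3-oxazolidin-2-one F4, with C3 set by the auxiliary.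
- LiBH4 would remove the auxiliary reductively to give (1S,2R)-2-[2-(benzyloxy)-4-(methoxymethoxy)phenyl]-1-{2-[(tert-butyldimethylsilyl)oxy]-6-methoxy-4-(methoxymethoxy)phenyl}propane-1,3-diol F5.
- Hydrogenolysis (H2, Pd/C) would cleave both the O2' benzyl ether and the doubly activated benzylic C4–OH bond, arriving at 13.

**Step 6.** The activated form of 4 may ionise, leading to C-benzylation of ring B or self-condensation, or the silyl group may migrate. The fallback is a Williamson etherification from 4 and 8, returning at 9. 4 would be converted at −20 °C (MsCl, Et3N, LiCl, THF) into tert-butyl[2-(chloromethyl)-3-methoxy-5-(methoxymethoxy)phenoxy]dimethylsilane F6, which would be added cold to the caesium phenoxide of 8 (Cs2CO3, DMF, 0 °C).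

**Step 10.** Cleavage at the crowded C4 may be sluggish, or traces of acid on the catalyst may remove the silyl group. The fallback replaces catalytic hydrogenation by electron-transfer cleavage of the benzylic C–O bond: lithium 4,4'-di-tert-butylbiphenylide in THF at −78 °C, from 12 directly to 13, with no new compound.

**Step 12.** The sigmatropic shift may go toward the substituted carbon C1', followed by irreversible intramolecular cycloaddition of the allenyl dienone, or the tertiary propargyl group may be lost thermally. The fallback avoids the propargyl ether altogether. 13 would be condensed with 3-methylbut-2-enal in the presence of PhB(OH)2 and a catalytic carboxylic acid in refluxing toluene (ortho-specific condensation through a cyclic boronate, then quinone methide electrocyclisation). This goes from 13 to 16, bypassing 14, with no new compound.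

**Step 14.** The very electron-rich magnesium phenoxide may over-react (hydroxymethylation, or methoxymethyl transfer to oxygen), or conversion at the flanked C8 may be incomplete. The fallback closes ring C first and formylates by directed metalation; it sets out from 17 and returns at 19.
- 17 would be cyclised under Mitsunobu conditions to (3R)-5-methoxy-7-(methoxymethoxy)-3-[5-(methoxymethoxy)-2,2-dimethyl-2H-chromen-8-yl]-3,4-dihydro-2H-chromene F7.
- Lithiation with n-BuLi and TMEDA should occur at C8, which is flanked by the MOM ether on O7 and by O1, whose in-plane lone pair points at C8; the O5 methyl group turns toward C6 and shields it.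
- A DMF quench would give 19.

## Further compounds

F1 | step 8 | methyl 2-[2-(benzyloxy)-4-(methoxymethoxy)phenyl]acetate | COC(=O)Cc1ccc(OCOC)cc1OCc1ccccc1
F2 | step 8 | 2-[2-(benzyloxy)-4-(methoxymethoxy)phenyl]acetic acid | OC(=O)Cc1ccc(OCOC)cc1OCc1ccccc1
F3 | step 8 | (4S)-4-benzyl-3-{2-[2-(benzyloxy)-4-(methoxymethoxy)phenyl]acetyl}-1,3-oxazolidin-2-one | O=C(Cc1ccc(OCOC)cc1OCc1ccccc1)N1[C@@H](Cc2ccccc2)COC1=O
F4 | step 8 | (4S)-4-benzyl-3-[(2S,3S)-2-[2-(benzyloxy)-4-(methoxymethoxy)phenyl]-3-{2-[(tert-butyldimethylsilyl)oxy]-6-methoxy-4-(methoxymethoxy)phenyl}-3-hydroxypropanoyl]-1,3-oxazolidin-2-one | O=C(N1[C@@H](Cc2ccccc2)COC1=O)[C@@H](c1ccc(OCOC)cc1OCc1ccccc1)[C@H](O)c1c(OC)cc(OCOC)cc1O[Si](C)(C)C(C)(C)C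
F5 | step 8 | (1S,2R)-2-[2-(benzyloxy)-4-(methoxymethoxy)phenyl]-1-{2-[(tert-butyldimethylsilyl)oxy]-6-methoxy-4-(methoxymethoxy)phenyl}propane-1,3-diol | OC[C@@H](c1ccc(OCOC)cc1OCc1ccccc1)[C@H](O)c1c(OC)cc(OCOC)cc1O[Si](C)(C)C(C)(C)C
F6 | step 6 | tert-butyl[2-(chloromethyl)-3-methoxy-5-(methoxymethoxy)phenoxy]dimethylsilane | COCOc1cc(OC)c(CCl)c(O[Si](C)(C)C(C)(C)C)c1
F0 | step 10 | none | none
F0 | step 12 | none | none
F7 | step 14 | (3R)-5-methoxy-7-(methoxymethoxy)-3-[5-(methoxymethoxy)-2,2-dimethyl-2H-chromen-8-yl]-3,4-dihydro-2H-chromene | COc1cc(OCOC)cc2c1C[C@H](c1ccc(OCOC)c3c1OC(C)(C)C=C3)CO2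
A1 | alternative 1 | (3R)-7-fluoro-5-methoxy-3-[5-(methoxymethoxy)-2,2-dimethyl-2H-chromen-8-yl]-3,4-dihydro-2H-chromene-8-carbaldehyde | COc1cc(F)c(C=O)c2c1C[C@H](c1ccc(OCOC)c3c1OC(C)(C)C=C3)CO2
A2 | alternative 1 | 2,6-difluoro-3-{(2R)-3-hydroxy-2-[5-(methoxymethoxy)-2,2-dimethyl-2H-chromen-8-yl]propyl}-4-methoxybenzaldehyde | OC[C@H](Cc1c(OC)cc(F)c(C=O)c1F)c1ccc(OCOC)c2c1OC(C)(C)C=C2
A3 | alternative 2 | (3R)-3-[2-(benzyloxy)-4-(methoxymethoxy)phenyl]-5,7-dimethoxy-3,4-dihydro-2H-chromen-2-ol (both C2 epimers) | COc1cc(OC)c2C[C@H](c3ccc(OCOC)cc3OCc3ccccc3)C(O)Oc2c1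
A4 | alternative 2 | 3,5-dimethoxy-2-[(4-methylbenzenesulfonyl)methyl]phenol | COc1cc(O)c(CS(=O)(=O)c2ccc(C)cc2)c(OC)c1
A5 | alternative 2 | 2-[2-(benzyloxy)-4-(methoxymethoxy)phenyl]acetaldehyde | O=CCc1ccc(OCOC)cc1OCc1ccccc1
A6 | alternative 3 | (4R)-4-{2-(benzyloxy)-4-[(triisopropylsilyl)oxy]phenyl}oxolan-2-one | O=C1C[C@H](c2ccc(O[Si](C(C)C)(C(C)C)C(C)C)cc2OCc2ccccc2)CO1
A7 | alternative 3 | 3-{2-(benzyloxy)-4-[(triisopropylsilyl)oxy]phenyl}cyclobutan-1-one | O=C1CC(c2ccc(O[Si](C(C)C)(C(C)C)C(C)C)cc2OCc2ccccc2)C1
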